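**Retrosynthetic overview**

- Sarothralin is reached by fluoride cleavage of its ring A bis-silyl ether; ring B (the 2-isobutyryl-6,6-dimethylcyclohexane-1,3,5-trione ring, written as its dienol) is the only ring that has to be built.
- Ring B is cut C3 + C3: the CMe2 carbon and the two ring C–O carbons beside it are dimethylmalonyl dichloride; the carbon carrying the CH2 bridge, the C–O carbon next to it and the carbon carrying the isobutyryl group are C2, C3 and C4 of a 1-aryl-6-methylheptane-3,5-dione, joined as its 1,3-dianion by two C-acylations.
- The diketone comes from opening a ring A dihydrocoumarin with the kinetic enolate of 3-methylbutan-2-one, then silylating the freed phenol.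
- The dihydrocoumarin comes from 2,4,6-trihydroxybenzophenone: silylating the para hydroxyl first leaves a mirror-symmetric resorcinol, so the acrylic acid annulation can give only one lactone and leaves one free hydroxyl (ortho to benzoyl, remote from the chain) for the prenyl ether.
- Ring order: ring A and the phenyl ring are bought; a temporary lactone ring is closed in step 2 and opened in step 4; ring B is closed in step 6.

Key step: step 6

Remark: the target has no stereocentre; ring B is written throughout in the dienol form of the target SMILES (its tautomers are one compound), and the intermediates of steps 4 and 6 that stay in the flask are written as lithium salts.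

**Step 1**
Reactants: 1 2,4,6-trihydroxybenzophenone; 2 triisopropylsilyl chloride
Product: 3 silyl ether 2,6-dihydroxy-4-(triisopropylsilyloxy)benzophenone
Conditions: TIPSCl (1.05 equiv), imidazole (2.2 equiv), DMF, 0 °C to rt
Reagents that add atoms: triisopropylsilyl chloride (2), CC(C)[Si](Cl)(C(C)C)C(C)C
Why: Regioselective phenol silylation: the para hydroxyl is the most acidic one and the only one neither flanked by the benzoyl group nor held in its hydrogen bond, so one equivalent of the bulky chloride should cap it and leave a resorcinol whose two free ring positions and two hydroxyls are equivalent.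

**Step 2**
Reactants: 3 silyl ether; 4 acrylic acid
Product: 6 dihydrocoumarin 8-benzoyl-7-hydroxy-5-(triisopropylsilyloxy)chroman-2-one, via ring-alkylated propanoic acid 5 (not isolated)
Conditions: acrylic acid (1.3 equiv), Amberlyst-15 (dry sulfonic acid resin), toluene, 100 °C, azeotropic removal of water
Reagents that add atoms: acrylic acid (4), C=CC(=O)O
Why: Acid-catalysed Friedel–Crafts conjugate addition of the resorcinol ring to acrylic acid followed by lactonisation, the known phenol/acrylic acid route to dihydrocoumarins; because the two nucleophilic ring carbons are equivalent and the only hydroxyl beside the new chain is an ortho one, a single lactone is possible, and the aryl triisopropylsilyl ether is expected to tolerate the anhydrous acid resin.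

**Step 3**
Reactants: 6 dihydrocoumarin; 7 prenyl bromide
Product: 8 prenyl ether 8-benzoyl-7-(3-methylbut-2-enyloxy)-5-(triisopropylsilyloxy)chroman-2-one
Conditions: prenyl bromide (1.3 equiv), K2CO3 (1.5 equiv), dry acetone, 50 °C
Reagents that add atoms: prenyl bromide (7), CC(C)=CCBr
Why: Williamson etherification of the single remaining phenol (hydrogen-bonded to the benzoyl group, hence warm carbonate), so the prenyl group can only arrive on the oxygen that is ortho to the benzoyl group and not next to the chain.

**Step 4**
Reactants: 8 prenyl ether; 9 3-methylbutan-2-one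
Product: 11 diketone 1-[3-benzoyl-2-hydroxy-4-(3-methylbut-2-enyloxy)-6-(triisopropylsilyloxy)phenyl]-6-methylheptane-3,5-dione, via lithium enolate 10 (not isolated)
Conditions: 9 (3.0 equiv), LiN(iPr)2 (3.0 equiv), THF, −78 °C; then 8, −78 to −40 °C; AcOH quench
Reagents that add atoms: 3-methylbutan-2-one (9), CC(C)C(C)=O
Why: Crossed Claisen acylation: the amide base deprotonates the methyl group of the ketone under kinetic control and the enolate opens the activated aryl lactone, after which the diketonate and the phenoxide formed resist further attack until the acidic quench.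

**Step 5**
Reactants: 11 diketone; 12 tert-butyldimethylsilyl chloride
Product: 13 diketone bis-silyl ether 1-[3-benzoyl-2-(tert-butyldimethylsilyloxy)-4-(3-methylbut-2-enyloxy)-6-(triisopropylsilyloxy)phenyl]-6-methylheptane-3,5-dione
Conditions: TBSCl (2.0 equiv), imidazole (4.0 equiv), 4-dimethylaminopyridine (0.1 equiv), DMF, 40 °C
Reagents that add atoms: tert-butyldimethylsilyl chloride (12), CC(C)(C)[Si](C)(C)Cl
Why: Imidazole-promoted phenol silylation, which on gentle warming should cap the hindered, hydrogen-bonded hydroxyl, while any silyl enol ether of the diketone is hydrolysed in the aqueous work-up.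

**Step 6**
Reactants: 13 diketone bis-silyl ether; 14 dimethylmalonyl dichloride
Product: 17 sarothralin bis-silyl ether 4-{[3-benzoyl-2-(tert-butyldimethylsilyloxy)-4-(3-methylbut-2-enyloxy)-6-(triisopropylsilyloxy)phenyl]methyl}-3,5-dihydroxy-6,6-dimethyl-2-(2-methylpropanoyl)cyclohexa-2,4-dien-1-one, via dilithium dienolate 15 (not isolated), via lithium enolate of the triketo acid chloride 16 (not isolated)
Conditions: lithium 2,2,6,6-tetramethylpiperidide (2.2 equiv), THF, −78 to −20 °C; cannulated into 14 (1.1 equiv), THF (0.01 M), −78 °C; then Et3N (3 equiv), 4-dimethylaminopyridine (0.2 equiv), −78 °C to rt; aq. citric acid work-up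
Reagents that add atoms: dimethylmalonyl dichloride (14), CC(C)(C(=O)Cl)C(=O)Cl
Why: Proposed new method: the hindered lithium amide removes first a C4 proton and then, under kinetic control, a proton of the less hindered C2 methylene (heptanedione numbering; not the isopropyl methine) to give dianion 15, whose more basic C2 terminus attacks one acyl chloride of 14 to give the triketone enolate 16, and C4 of 16 then attacks the second acyl chloride, so that both new C–C bonds end in ring B. The nearest known chemistry is the terminal C-acylation of 1,3-diketone dianions by esters, the [3+3] condensation of 1,3-dinucleophiles with malonyl dichlorides (which frequently ends in O-acylated pyranones) and the amine-catalysed rearrangement of enol esters to 2-acyl-1,3-diones; their union on a non-enolisable malonyl dichloride is untested. Ring B closes by a 6-(enolendo)-exo-trig acylation that the gem-dimethyl group should accelerate, and no stereocentre is created. The step needs carbon and not oxygen to end up acylated, which Et3N and 4-dimethylaminopyridine should ensure by reopening any enol ester as an acylpyridinium ion until the acyl group rests on C4, the delocalised trione enolate being the most stable species in the flask. The tetramethylpiperidide is chosen because its amine cannot pass a hydride to the diaryl ketone and is too hindered to be acylated at a useful rate, 14 has no alpha hydrogen and so cannot form a ketene, and adding 15 to cold dilute 14 keeps the dianion from deprotonating 16 or linking two chains.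

**Step 7**
Reactants: 17 sarothralin bis-silyl ether
Product: 18 sarothralin
Conditions: tetrabutylammonium fluoride (2.5 equiv), AcOH (3 equiv), THF, 0 °C
Reagents that add atoms: none
Why: Fluoride-mediated cleavage of both aryl silyl ethers, buffered with acetic acid so that the acidic trione, the prenyl ether and the methylene bridge are not exposed to strong base.

**Compound list**

1 | 2,4,6-trihydroxybenzophenone | O=C(c1ccccc1)c1c(O)cc(O)cc1O | starting material
2 | triisopropylsilyl chloride | CC(C)[Si](Cl)(C(C)C)C(C)C | starting material
3 | 2,6-dihydroxy-4-(triisopropylsilyloxy)benzophenone | O=C(c1ccccc1)c1c(O)cc(O[Si](C(C)C)(C(C)C)C(C)C)cc1O | intermediate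
4 | acrylic acid | C=CC(=O)O | starting material
5 | 3-[3-benzoyl-2,4-dihydroxy-6-(triisopropylsilyloxy)phenyl]propanoic acid (formed in the flask in step 2) | OC(=O)CCc1c(O)c(C(=O)c2ccccc2)c(O)cc1O[Si](C(C)C)(C(C)C)C(C)C | intermediate
6 | 8-benzoyl-7-hydroxy-5-(triisopropylsilyloxy)chroman-2-one | O=C1CCc2c(O[Si](C(C)C)(C(C)C)C(C)C)cc(O)c(C(=O)c3ccccc3)c2O1 | intermediate
7 | prenyl bromide (1-bromo-3-methylbut-2-ene) | CC(C)=CCBr | starting material
8 | 8-benzoyl-7-(3-methylbut-2-enyloxy)-5-(triisopropylsilyloxy)chroman-2-one | CC(C)=CCOc1cc(O[Si](C(C)C)(C(C)C)C(C)C)c2CCC(=O)Oc2c1C(=O)c1ccccc1 | intermediate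
9 | 3-methylbutan-2-one | CC(C)C(C)=O | starting material
10 | lithium 3-methylbut-1-en-2-olate (formed in the flask in step 4) | [Li+].CC(C)C([O-])=C | intermediate
11 | 1-[3-benzoyl-2-hydroxy-4-(3-methylbut-2-enyloxy)-6-(triisopropylsilyloxy)phenyl]-6-methylheptane-3,5-dione | CC(C)C(=O)CC(=O)CCc1c(O[Si](C(C)C)(C(C)C)C(C)C)cc(OCC=C(C)C)c(C(=O)c2ccccc2)c1O | intermediate
12 | tert-butyldimethylsilyl chloride | CC(C)(C)[Si](C)(C)Cl | starting material
13 | 1-[3-benzoyl-2-(tert-butyldimethylsilyloxy)-4-(3-methylbut-2-enyloxy)-6-(triisopropylsilyloxy)phenyl]-6-methylheptane-3,5-dione (key-step precursor) | CC(C)C(=O)CC(=O)CCc1c(O[Si](C(C)C)(C(C)C)C(C)C)cc(OCC=C(C)C)c(C(=O)c2ccccc2)c1O[Si](C)(C)C(C)(C)C | intermediate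
14 | dimethylmalonyl dichloride | CC(C)(C(=O)Cl)C(=O)Cl | starting material
15 | dilithium 1,3-dienolate of 13 (formed in the flask in step 6) | [Li+].[Li+].CC(C)C([O-])=CC([O-])=CCc1c(O[Si](C(C)C)(C(C)C)C(C)C)cc(OCC=C(C)C)c(C(=O)c2ccccc2)c1O[Si](C)(C)C(C)(C)C | intermediate
16 | lithium enolate of 4-(arylmethyl)-2,2,8-trimethyl-3,5,7-trioxononanoyl chloride, aryl as in 13 (formed in the flask in step 6) | [Li+].CC(C)C([O-])=CC(=O)C(Cc1c(O[Si](C(C)C)(C(C)C)C(C)C)cc(OCC=C(C)C)c(C(=O)c2ccccc2)c1O[Si](C)(C)C(C)(C)C)C(=O)C(C)(C)C(Cl)=O | intermediate
17 | sarothralin ring A bis-silyl ether (key-step product) | CC(C)=CCOc1cc(O[Si](C(C)C)(C(C)C)C(C)C)c(CC2=C(O)C(C)(C)C(=O)C(C(=O)C(C)C)=C2O)c(O[Si](C)(C)C(C)(C)C)c1C(=O)c1ccccc1 | intermediate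
18 | sarothralin | CC(C)=CCOc1cc(O)c(CC2=C(O)C(C)(C)C(=O)C(C(=O)C(C)C)=C2O)c(O)c1C(=O)c1ccccc1 | target

**Step count and risks**

Total steps: 7. Longest linear sequence: 7 steps (1 to 18).

Steps most likely to fail:

Step 6 (proposed method). Three processes could defeat it: proton transfer from the acylated intermediate to unreacted dianion, ring closure through oxygen that the acyl-transfer catalyst fails to correct, and coupling of two chains through one dichloride. The fallback uses known chemistry, sets out from 13 and returns at 17. The dianion of 13 (lithium 2,2,6,6-tetramethylpiperidide, 3.1 equiv, THF) is acylated at C2 with dimethyl 2,2-dimethylmalonate, the established ester acylation of diketone dianions, to give methyl 4-(arylmethyl)-2,2,8-trimethyl-3,5,7-trioxononanoate F1. NaH in THF then closes ring B by a Dieckmann-type Claisen condensation of the triketo ester to give 17. Methoxide is a poorer leaving group than chloride, so O-acylation does not compete. Partial loss of a silyl group at this stage would be harmless because step 7 removes both.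

Step 2. The silyl ether could be cleaved by the hot acid before the C–C bond forms, which would free the para hydroxyl and open a second mode of lactonisation; double annulation or polymerisation of acrylic acid are further risks. The fallback sets out from 3 and returns at 6. Propiolic acid with catalytic Pd(OAc)2 in CF3CO2H/CH2Cl2 at room temperature (hydroarylation then lactonisation, known for electron-rich phenols) should give 8-benzoyl-7-hydroxy-5-(triisopropylsilyloxy)coumarin F2, again the only regioisomer the symmetric substrate allows. Hydrogenation of its C3–C4 double bond (H2, palladium on carbon, EtOAc) then gives 6, with no prenyl group yet present to suffer.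

Step 5. Silylation of the hindered, hydrogen-bonded phenol may be slow, with competing silylation of the diketone enol or ketalisation of the hydroxy diketone on handling. The fallback sets out from 8 and returns at 13, so the diketone is made only after the phenol is protected. The lactone is opened with ClMgN(OMe)Me (from MeNHOMe·HCl and iPrMgCl, THF, −20 °C) to give the N-methoxy-N-methylamide F3. Its phenol is silylated (TBSOTf, 2,6-lutidine, CH2Cl2, 0 °C) to give the silylated amide F4. Lithium enolate 10 (3 equiv, THF, −78 to 0 °C) is then acylated by the amide to give 13.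

**Further compounds**

F1 | step 6 | methyl 4-{[3-benzoyl-2-(tert-butyldimethylsilyloxy)-4-(3-methylbut-2-enyloxy)-6-(triisopropylsilyloxy)phenyl]methyl}-2,2,8-trimethyl-3,5,7-trioxononanoate | COC(=O)C(C)(C)C(=O)C(Cc1c(O[Si](C(C)C)(C(C)C)C(C)C)cc(OCC=C(C)C)c(C(=O)c2ccccc2)c1O[Si](C)(C)C(C)(C)C)C(=O)CC(=O)C(C)C
F2 | step 2 | 8-benzoyl-7-hydroxy-5-(triisopropylsilyloxy)-2H-chromen-2-one | O=C1C=Cc2c(O[Si](C(C)C)(C(C)C)C(C)C)cc(O)c(C(=O)c3ccccc3)c2O1
F3 | step 5 | 3-[3-benzoyl-2-hydroxy-4-(3-methylbut-2-enyloxy)-6-(triisopropylsilyloxy)phenyl]-N-methoxy-N-methylpropanamide | CON(C)C(=O)CCc1c(O[Si](C(C)C)(C(C)C)C(C)C)cc(OCC=C(C)C)c(C(=O)c2ccccc2)c1O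
F4 | step 5 | 3-[3-benzoyl-2-(tert-butyldimethylsilyloxy)-4-(3-methylbut-2-enyloxy)-6-(triisopropylsilyloxy)phenyl]-N-methoxy-N-methylpropanamide | CON(C)C(=O)CCc1c(O[Si](C(C)C)(C(C)C)C(C)C)cc(OCC=C(C)C)c(C(=O)c2ccccc2)c1O[Si](C)(C)C(C)(C)C
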